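**Strategy.** The ten-membered carbocycle is disconnected at the bond between the dienone carbonyl carbon C2 and the vinyl carbon C3 (germacrane numbering). An intramolecular Nozaki–Hiyama–Kishi reaction adds a (Z)-C3 alkenyl iodide to a C2 enal and closes the ring in one operation, in the presence of the α-methylene lactone and the tiglate. It leaves a doubly allylic carbinol that is oxidised to the cross-conjugated dienone. The step exploits the (Z)-C3=C4 alkene, the (E)-C10=C1 alkene and the trans-fused γ-lactone (C6/C7) as turn elements. The acyclic precursor comes from a zinc Barbier union of a C3–C7 bromobutenolide with a five-carbon aldehyde (C8, C9, C10, C1, C2), which sets C7 and C8.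

Key step: step 13

Remark: germacrane numbering is used throughout (C2 dienone carbonyl, C3 vinyl CH next to methyl-bearing C4, C5 carbinol, C6 lactone-oxygen carbon, C7 ring fusion, C8 tiglate carbinol, C9 CH2, C10 methyl-bearing alkene carbon, C1 vinyl CH, C11/C12/C13 lactone α-carbon, carbonyl and exo-methylene). The C2 carbinol of 26 is assumed to form as a mixture of epimers and is left undefined in its SMILES.

**Fragment A (bromobutenolide 14)**

Step 1
Reactants: 1 prop-2-yn-1-ol
Product: 3 (Z)-3-iodo-2-methylprop-2-en-1-ol, via alkenylmagnesium alkoxide 2 (not isolated)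
Conditions: MeMgBr (3 equiv), CuI (10 mol %), THF, −10 °C to rt; then I2, −78 to 0 °C; aq NH4Cl
Reagents that add atoms: methylmagnesium bromide C[Mg]Br; iodine II
Why: Copper-catalysed anti-carbomagnesiation of the propargylic magnesium alkoxide puts methyl on the inner and magnesium on the terminal alkyne carbon inside a five-membered chelate (2), so iodinolysis with retention should leave iodine cis to the CH2OH group, the Z geometry needed for C3=C4.

Step 2
Reactants: 3 (Z)-3-iodo-2-methylprop-2-en-1-ol
Product: 4 (Z)-3-iodo-2-methylprop-2-enal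
Conditions: MnO2, CH2Cl2, rt, dark; filtered and used at once
Reagents that add atoms: none
Why: Allylic alcohol oxidation on MnO2 is neutral and heterogeneous, which should preserve the Z geometry of the sensitive β-iodoenal.

Step 3
Reactants: 4 (Z)-3-iodo-2-methylprop-2-enal; 5 allyl methoxymethyl ether
Product: 8 (1Z,3S,4S)-1-iodo-4-(methoxymethoxy)-2-methylhexa-1,5-dien-3-ol, via alkoxyallylborane 6 (not isolated), via borinate ester 7 (not isolated)
Conditions: 5, s-BuLi, THF, −78 °C; (+)-Ipc2BOMe [from (−)-α-pinene]; BF3·OEt2; then 4, −78 °C to rt; NaOH, H2O2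
Reagents that add atoms: none
Why: Brown alkoxyallylboration through a closed chair transition state, in which the (Z)-γ-alkoxyallyl geometry should give the syn (threo) C5/C6 relationship and the isopinocampheyl groups from (−)-α-pinene should direct attack to the Re face of the aldehyde, setting C5 (S) and C6 (S).

Step 4
Reactants: 8 (1Z,3S,4S)-1-iodo-4-(methoxymethoxy)-2-methylhexa-1,5-dien-3-ol
Product: 9 tert-butyl{[(1Z,3S,4S)-1-iodo-4-(methoxymethoxy)-2-methylhexa-1,5-dien-3-yl]oxy}dimethylsilane
Conditions: TBSOTf, 2,6-lutidine, CH2Cl2, −78 to 0 °C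
Reagents that add atoms: tert-butyldimethylsilyl triflate CC(C)(C)[Si](C)(C)OS(=O)(=O)C(F)(F)F
Why: Silylation with the silyl triflate should protect the hindered allylic C5 hydroxyl, the only free OH, so that O5 stays masked until the last step.

Step 5
Reactants: 9 tert-butyl{[(1Z,3S,4S)-1-iodo-4-(methoxymethoxy)-2-methylhexa-1,5-dien-3-yl]oxy}dimethylsilane
Product: 11 (3S,4S,5Z)-4-(tert-butyldimethylsilyloxy)-6-iodo-5-methylhexa-1,5-dien-3-ol, via bipyridinium acetal salt 10 (not isolated)
Conditions: TMSOTf, 2,2'-bipyridyl, CH2Cl2, 0 °C; then H2O, rt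
Reagents that add atoms: none
Why: Lewis-acid exchange of the MOM acetal to the pyridinium N,O-acetal 10 and its hydrolysis should free the C6 hydroxyl under buffered, non-protic conditions that spare the secondary TBS ether and the iodoalkene.

Step 6
Reactants: 11 (3S,4S,5Z)-4-(tert-butyldimethylsilyloxy)-6-iodo-5-methylhexa-1,5-dien-3-ol; 12 2-(bromomethyl)acrylic acid
Product: 13 (3S,4S,5Z)-4-(tert-butyldimethylsilyloxy)-6-iodo-5-methylhexa-1,5-dien-3-yl 2-(bromomethyl)acrylate
Conditions: DCC, DMAP (cat.), CH2Cl2, 0 °C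
Reagents that add atoms: none
Why: Steglich esterification of the C6 hydroxyl should bring in C12, C11, C13 and the allylic bromide in one piece, with C6 retained because only the O–H bond reacts.

Step 7
Reactants: 13 (3S,4S,5Z)-4-(tert-butyldimethylsilyloxy)-6-iodo-5-methylhexa-1,5-dien-3-yl 2-(bromomethyl)acrylate
Product: 14 (5S)-3-(bromomethyl)-5-[(1S,2Z)-1-(tert-butyldimethylsilyloxy)-3-iodo-2-methylprop-2-en-1-yl]furan-2(5H)-one
Conditions: second-generation Grubbs catalyst (H2IMes)(PCy3)Cl2Ru=CHPh (5–10 mol %), CH2Cl2, 40 °C, 0.01 M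
Reagents that add atoms: none
Why: Ring-closing metathesis between the terminal vinyl group and the acrylate alkene should form the butenolide C7=C11 bond with loss of ethylene, while the trisubstituted iodoalkene is inert to the ruthenium carbene.

**Fragment B (aldehyde 18)**

Step 8
Reactants: 15 (E)-3-methylpent-2-en-4-yn-1-ol
Product: 16 triethyl{[(E)-3-methylpent-2-en-4-yn-1-yl]oxy}silane
Conditions: TESCl, imidazole, CH2Cl2, 0 °C
Reagents that add atoms: chlorotriethylsilane CC[Si](Cl)(CC)CC
Why: Standard silylation of the primary allylic alcohol, with the triethylsilyl group chosen because step 12 can oxidise it off directly.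

Step 9
Reactants: 16 triethyl{[(E)-3-methylpent-2-en-4-yn-1-yl]oxy}silane
Product: 18 (E)-3-methyl-5-(triethylsilyloxy)pent-3-enal, via dienylborane 17 (not isolated)
Conditions: Cy2BH, THF, 0 °C; then H2O2, aq NaOAc, 0 °C
Reagents that add atoms: hydrogen peroxide OO
Why: Chemoselective syn-hydroboration of the terminal alkyne by the bulky dialkylborane puts boron on the terminal carbon, and buffered oxidation gives a dienol that should tautomerise by kinetic α-protonation to the β,γ-unsaturated aldehyde with the E-alkene intact.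

**Union and endgame**

Step 10
Reactants: 14 (5S)-3-(bromomethyl)-5-[(1S,2Z)-1-(tert-butyldimethylsilyloxy)-3-iodo-2-methylprop-2-en-1-yl]furan-2(5H)-one; 18 (E)-3-methyl-5-(triethylsilyloxy)pent-3-enal
Product: 20 (4R,5S)-5-[(1S,2Z)-1-(tert-butyldimethylsilyloxy)-3-iodo-2-methylprop-2-en-1-yl]-4-[(1S,3E)-1-hydroxy-3-methyl-5-(triethylsilyloxy)pent-3-en-1-yl]-3-methylideneoxolan-2-one, via allylzinc bromide 19 (not isolated)
Conditions: Zn dust, THF/sat. aq NH4Cl, 0 °C to rt
Reagents that add atoms: none
Why: Barbier allylation in which allylzinc 19 attacks through its γ-carbon (C7) in a Zimmerman–Traxler chair, anti to the C5-bearing substituent at C6 (trans-lactone, C7 R) and with the aldehyde residue equatorial (C8 S), while the double bond moves to the exo-methylene position.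

Step 11
Reactants: 20 Barbier adduct (C8 alcohol); 21 tiglic acid
Product: 23 (1S,3E)-1-{(2S,3R)-2-[(1S,2Z)-1-(tert-butyldimethylsilyloxy)-3-iodo-2-methylprop-2-en-1-yl]-4-methylidene-5-oxooxolan-3-yl}-3-methyl-5-(triethylsilyloxy)pent-3-en-1-yl (E)-2-methylbut-2-enoate, via mixed anhydride 22 (not isolated)
Conditions: 21, 2,4,6-trichlorobenzoyl chloride, Et3N, toluene, rt; then 20, DMAP, rt
Reagents that add atoms: none
Why: Yamaguchi esterification should acylate the hindered C8 hydroxyl with retention at C8, fast enough to outrun O6-to-O8 translactonisation, and keeps the thermodynamically preferred E-tiglate geometry.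

Step 12
Reactants: 23 C8 tiglate with primary TES ether
Product: 24 (1S,3E)-1-{(2S,3R)-2-[(1S,2Z)-1-(tert-butyldimethylsilyloxy)-3-iodo-2-methylprop-2-en-1-yl]-4-methylidene-5-oxooxolan-3-yl}-3-methyl-5-oxopent-3-en-1-yl (E)-2-methylbut-2-enoate
Conditions: (COCl)2, DMSO, CH2Cl2, −78 to −40 °C; Et3N, −78 to −30 °C, cold quench
Reagents that add atoms: none
Why: Under Swern conditions a primary triethylsilyl ether is attacked at oxygen by the chlorosulfonium salt and should be oxidised directly to the (E)-enal carrying C2, while the secondary TBS ether does not react.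

Step 13
Reactants: 24 iodo-enal (C3 alkenyl iodide, C2 aldehyde)
Product: 26 molephantinin 5-O-TBS ether with a C2 carbinol in place of the ketone (C2 epimers), via alkenylchromium dichloride 25 (not isolated)
Conditions: CrCl2 (10 equiv), NiCl2 (cat.), degassed DMSO, rt, 2 mM, slow addition of 24
Reagents that add atoms: none
Why: Zerovalent nickel, formed from NiCl2 by CrCl2, inserts into the C3–I bond with retention of the Z geometry and hands the alkenyl group to trivalent chromium (25), which adds 1,2 to the C2 aldehyde; aqueous work-up frees the C2 carbinol. The closest known reaction type is the intramolecular Nozaki–Hiyama–Kishi macrocyclisation used for medium-ring allylic alcohols. The ten-membered carbocycle closes by 10-exo-trig attack on the carbonyl carbon, forming the C2–C3 bond. The new C2 stereocentre is not controlled and need not be, since both epimers converge in step 14; C5, C6, C7 and C8 are untouched. The step needs chemoselectivity for the aldehyde over the lactone, the tiglate and the α-methylene lactone, which alkenylchromium reagents provide, and cyclisation over oligomerisation, which high dilution and the turn elements (Z)-C3=C4, (E)-C10=C1 and the trans-fused lactone should secure.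

Step 14
Reactants: 26 macrocyclic C2 carbinol
Product: 27 molephantinin 5-O-tert-butyldimethylsilyl ether
Conditions: Dess–Martin periodinane, NaHCO3, CH2Cl2, 0 °C to rt
Reagents that add atoms: none
Why: Dess–Martin oxidation of the doubly allylic C2 alcohol should give the cross-conjugated dienone under buffered conditions and merge both C2 epimers.

Step 15
Reactants: 27 molephantinin 5-O-tert-butyldimethylsilyl ether
Product: 28 molephantinin
Conditions: HF·pyridine, pyridine, THF, 0 °C to rt
Reagents that add atoms: none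
Why: Buffered fluoride-mediated cleavage of the Si–O bond should free the C5 hydroxyl without touching the dienone, the tiglate or the α-methylene lactone.

**Compound list**

1 | prop-2-yn-1-ol | C#CCO | starting material
2 | bromo[(Z)-3-(bromomagnesiooxy)-2-methylprop-1-en-1-yl]magnesium | C/C(CO[Mg]Br)=C/[Mg]Br | intermediate
3 | (Z)-3-iodo-2-methylprop-2-en-1-ol | C/C(CO)=C/I | intermediate
4 | (Z)-3-iodo-2-methylprop-2-enal | C/C(C=O)=C/I | intermediate
5 | allyl methoxymethyl ether, 3-(methoxymethoxy)prop-1-ene | C=CCOCOC | starting material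
6 | [(Z)-3-(methoxymethoxy)allyl]diisopinocampheylborane, Ipc from (−)-α-pinene | COCO/C=C\CB([C@H]1C[C@H]2C[C@@H]([C@@H]1C)C2(C)C)[C@H]1C[C@H]2C[C@@H]([C@@H]1C)C2(C)C | intermediate
7 | diisopinocampheylborinate ester of 8 (O5–B) | C=C[C@H](OCOC)[C@@H](OB([C@H]1C[C@H]2C[C@@H]([C@@H]1C)C2(C)C)[C@H]1C[C@H]2C[C@@H]([C@@H]1C)C2(C)C)/C(C)=C\I | intermediate
8 | (1Z,3S,4S)-1-iodo-4-(methoxymethoxy)-2-methylhexa-1,5-dien-3-ol | C=C[C@H](OCOC)[C@@H](O)/C(C)=C\I | intermediate
9 | tert-butyl{[(1Z,3S,4S)-1-iodo-4-(methoxymethoxy)-2-methylhexa-1,5-dien-3-yl]oxy}dimethylsilane | C=C[C@H](OCOC)[C@@H](O[Si](C)(C)C(C)(C)C)/C(C)=C\I | intermediate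
10 | 1-({[(3S,4S,5Z)-4-(tert-butyldimethylsilyloxy)-6-iodo-5-methylhexa-1,5-dien-3-yl]oxy}methyl)-2,2'-bipyridin-1-ium triflate | C=C[C@H](OC[n+]1ccccc1-c1ccccn1)[C@@H](O[Si](C)(C)C(C)(C)C)/C(C)=C\I.[O-]S(=O)(=O)C(F)(F)F | intermediate
11 | (3S,4S,5Z)-4-(tert-butyldimethylsilyloxy)-6-iodo-5-methylhexa-1,5-dien-3-ol | C=C[C@H](O)[C@@H](O[Si](C)(C)C(C)(C)C)/C(C)=C\I | intermediate
12 | 2-(bromomethyl)acrylic acid | C=C(CBr)C(=O)O | starting material
13 | (3S,4S,5Z)-4-(tert-butyldimethylsilyloxy)-6-iodo-5-methylhexa-1,5-dien-3-yl 2-(bromomethyl)acrylate | C=C[C@H](OC(=O)C(=C)CBr)[C@@H](O[Si](C)(C)C(C)(C)C)/C(C)=C\I | intermediate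
14 | (5S)-3-(bromomethyl)-5-[(1S,2Z)-1-(tert-butyldimethylsilyloxy)-3-iodo-2-methylprop-2-en-1-yl]furan-2(5H)-one | O=C1O[C@@H](C=C1CBr)[C@@H](O[Si](C)(C)C(C)(C)C)/C(C)=C\I | intermediate
15 | (E)-3-methylpent-2-en-4-yn-1-ol | C#C/C(C)=C/CO | starting material
16 | triethyl{[(E)-3-methylpent-2-en-4-yn-1-yl]oxy}silane | C#C/C(C)=C/CO[Si](CC)(CC)CC | intermediate
17 | dicyclohexyl[(1E,3E)-3-methyl-5-(triethylsilyloxy)penta-1,3-dien-1-yl]borane | CC[Si](CC)(CC)OC/C=C(C)/C=C/B(C1CCCCC1)C1CCCCC1 | intermediate
18 | (E)-3-methyl-5-(triethylsilyloxy)pent-3-enal | O=CC/C(C)=C/CO[Si](CC)(CC)CC | intermediate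
19 | allylzinc bromide from 14 (Zn on the former CH2Br carbon) | Br[Zn]CC1=C[C@H](OC1=O)[C@@H](O[Si](C)(C)C(C)(C)C)/C(C)=C\I | intermediate
20 | (4R,5S)-5-[(1S,2Z)-1-(tert-butyldimethylsilyloxy)-3-iodo-2-methylprop-2-en-1-yl]-4-[(1S,3E)-1-hydroxy-3-methyl-5-(triethylsilyloxy)pent-3-en-1-yl]-3-methylideneoxolan-2-one | C=C1C(=O)O[C@@H]([C@H]1[C@@H](O)C/C(C)=C/CO[Si](CC)(CC)CC)[C@@H](O[Si](C)(C)C(C)(C)C)/C(C)=C\I | intermediate
21 | tiglic acid, (E)-2-methylbut-2-enoic acid | C/C=C(\C)C(=O)O | starting material
22 | (E)-2-methylbut-2-enoic 2,4,6-trichlorobenzoic anhydride | C/C=C(\C)C(=O)OC(=O)c1c(Cl)cc(Cl)cc1Cl | intermediate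
23 | C8 tiglate of 20 (primary TES ether, C5 TBS ether, C3 iodide) | C=C1C(=O)O[C@@H]([C@H]1[C@@H](OC(=O)/C(C)=C/C)C/C(C)=C/CO[Si](CC)(CC)CC)[C@@H](O[Si](C)(C)C(C)(C)C)/C(C)=C\I | intermediate
24 | C2 enal of 23 (seco-aldehyde, C3 iodide) | C=C1C(=O)O[C@@H]([C@H]1[C@@H](OC(=O)/C(C)=C/C)C/C(C)=C/C=O)[C@@H](O[Si](C)(C)C(C)(C)C)/C(C)=C\I | intermediate
25 | alkenylchromium dichloride from 24 (trivalent chromium on C3) | C=C1C(=O)O[C@@H]([C@H]1[C@@H](OC(=O)/C(C)=C/C)C/C(C)=C/C=O)[C@@H](O[Si](C)(C)C(C)(C)C)/C(C)=C\[Cr](Cl)Cl | intermediate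
26 | molephantinin 5-O-TBS ether with C2 carbinol in place of the ketone (C2 epimers) | C=C1C(=O)O[C@H]2[C@H]1[C@@H](OC(=O)/C(C)=C/C)C/C(C)=C/C(O)/C=C(/C)[C@@H]2O[Si](C)(C)C(C)(C)C | intermediate
27 | molephantinin 5-O-tert-butyldimethylsilyl ether | C=C1C(=O)O[C@H]2[C@H]1[C@@H](OC(=O)/C(C)=C/C)C/C(C)=C/C(=O)/C=C(/C)[C@@H]2O[Si](C)(C)C(C)(C)C | intermediate
28 | molephantinin | C=C1C(=O)O[C@H]2[C@H]1[C@@H](OC(=O)/C(C)=C/C)C/C(C)=C/C(=O)/C=C(/C)[C@@H]2O | target

**Step count.** Total: 15 steps. Longest linear sequence: 13 steps (steps 1–7 and 10–15).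

**Steps most likely to fail**

Step 13. Closure of the strained ten-membered ring may be slow, so that the alkenylchromium species is protonated (net reduction of the C–I bond) or adds intermolecularly (oligomerisation). The fallback keeps the same C2–C3 bond but forms it as an acyl–alkenyl coupling. It sets out from 24: Pinnick oxidation (NaClO2, NaH2PO4, 2-methyl-2-butene) would give the carboxylic acid F1, and EtSH with EDC and DMAP the S-ethyl thioester F2. Me3SnSnMe3 with Pd(PPh3)4 would then exchange iodine for tin to give the alkenylstannane F3. A Liebeskind–Srogl ketone synthesis under high dilution (Pd2(dba)3, tri(2-furyl)phosphine, copper diphenylphosphinate CuO2PPh2) should close the ring directly to dienone 27, where the route is rejoined without step 14.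

Step 7. The allylic bromide may be lost by substitution or may decompose the ruthenium carbene before ring closure. The fallback carries no bromide through the metathesis and sets out from 11. Methacryloyl chloride, Et3N and DMAP would give the methacrylate ester F4. Ring-closing metathesis with the same second-generation Grubbs catalyst would give the 3-methylbutenolide F5. Wohl–Ziegler bromination (NBS, AIBN, PhCF3, 80 °C) of the butenolide methyl group would return to 14.

Step 9. The C10=C1 double bond may migrate into conjugation with the new aldehyde during oxidation of the dienylborane, or the alkyne may be hydroborated twice. The fallback makes the aldehyde by alcohol oxidation instead and sets out from 16. Semi-hydrogenation (H2, Lindlar catalyst Pd/CaCO3 poisoned with Pb(OAc)2, quinoline) would give the diene F6. Hydroboration of its terminal vinyl group with 9-BBN and oxidation with NaBO3 would give the homoallylic alcohol F7. Dess–Martin oxidation with NaHCO3 would return to 18.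

**Further compounds**

F1 | step 13 | C2 carboxylic acid from 24 (C3 iodide retained) | C=C1C(=O)O[C@@H]([C@H]1[C@@H](OC(=O)/C(C)=C/C)C/C(C)=C/C(=O)O)[C@@H](O[Si](C)(C)C(C)(C)C)/C(C)=C\I
F2 | step 13 | S-ethyl thioester of F1 | C=C1C(=O)O[C@@H]([C@H]1[C@@H](OC(=O)/C(C)=C/C)C/C(C)=C/C(=O)SCC)[C@@H](O[Si](C)(C)C(C)(C)C)/C(C)=C\I
F3 | step 13 | (Z)-alkenyl(trimethyl)stannane thioester | C=C1C(=O)O[C@@H]([C@H]1[C@@H](OC(=O)/C(C)=C/C)C/C(C)=C/C(=O)SCC)[C@@H](O[Si](C)(C)C(C)(C)C)/C(C)=C\[Sn](C)(C)C
F4 | step 7 | (3S,4S,5Z)-4-(tert-butyldimethylsilyloxy)-6-iodo-5-methylhexa-1,5-dien-3-yl methacrylate | C=C[C@H](OC(=O)C(C)=C)[C@@H](O[Si](C)(C)C(C)(C)C)/C(C)=C\I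
F5 | step 7 | (5S)-5-[(1S,2Z)-1-(tert-butyldimethylsilyloxy)-3-iodo-2-methylprop-2-en-1-yl]-3-methylfuran-2(5H)-one | CC1=C[C@H](OC1=O)[C@@H](O[Si](C)(C)C(C)(C)C)/C(C)=C\I
F6 | step 9 | triethyl{[(E)-3-methylpenta-2,4-dien-1-yl]oxy}silane | C=C/C(C)=C/CO[Si](CC)(CC)CC
F7 | step 9 | (E)-3-methyl-5-(triethylsilyloxy)pent-3-en-1-ol | OCC/C(C)=C/CO[Si](CC)(CC)CC
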